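## The problem

Target **20** is a 2,3-dihydrobenzofuran. Ring A (C3a, C4, C5, C6, C7, C7a) is fused through C3a and C7a to the five-membered ring O1–C2–C3; C2 carries a 1-formylvinyl group, C3 an isovalerate, and C5 a 1-acyloxyethyl chain. There are four stereocentres: C2 (R) and C3 (S), trans across the dihydrofuran; the side-chain carbinol C1′ (R); and the α-carbon of the 2-methylbutanoate (R). C2 and C3 are neighbours, so one can direct the other. C1′ is separated from them by the arene and has to be set by a reagent, and the acid stereocentre is best bought. Two different acyl groups sit on two secondary benzylic oxygens, so each must be introduced when only one hydroxyl is free. Three groups limit the conditions: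

- the α-substituted acrolein, a Michael acceptor that polymerises;
- the C3 acyloxy group, benzylic and β to H2, whose loss gives the aromatic benzofuran;
- the C1′ ester, para to O1 and therefore ionisable under acid.

The feature that invites the key step is the pattern of ring A: O1 on C7a, the only carbon substituent on C5 para to it, and hydrogen on C4, C6 and C7. A 2-pyrone-5-carboxylate that takes up a ketene acetal and loses CO2 gives exactly this pattern. The remaining atoms O1, C2, C3, C3a and C7a are then a γ-butyrolactone, with C7a as the carbonyl carbon and C3a as the α-carbon.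

## Retrosynthesis

**20 ⇒ 18.** The formyl oxygen is removed, so the last forward step is oxidation of the allylic methyl group of diester **18**. The enal is the most fragile group and should appear last. The isopropenyl group is inert to organomagnesium reagents, fluoride, acylation and borane-free hydride. Carrying an oxygenated vinyl group from the start would need a functionalised vinyl metal and one more protecting group. The forward reaction must choose the methyl group over the C2 methine and spare two benzylic esters. A catalytic SeO2 oxidation through allylic alcohol **19**, finished with MnO2, is planned.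

**18 ⇒ 16 + 17, then 16 ⇒ 15.** The C1′–O acyl bond is cut to alcohol **16** and (R)-2-methylbutanoic acid **17**. The C1′–H bond is then cut to aryl methyl ketone **15**. The acid stereocentre is bought. C1′ is too far from C2 and C3 for substrate control, so an enantioselective ketone reduction is the natural choice. The isovalerate is already on C3 at this stage, so the two benzylic oxygens never need to be told apart. The reduction must select one face of the ketone without touching the alkene or the ester. The esterification must not ionise the benzylic alcohol.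

**15 ⇒ 14 ⇒ 13 ⇒ 12 ⇒ 11.** The C3–O acyl bond is cut to alcohol **14**, and the alcohol is masked as silyl ether **13**. The acetyl C–CH3 bond is cut through Weinreb amide **12** back to methyl ester **11**. The ester oxidation level is what a coumalate delivers. The silyl ether guards C3–O during the two organomagnesium steps, which an isovalerate would not survive. Compound **11** holds only the two ring stereocentres and one carbonyl group.

**11 ⇒ 7 + 8 (key disconnection).** C7a–C7 and C3a–C4 are cut, which takes ring A apart into methyl coumalate **8** and lactone-derived ketene acetal **7**. The neighbouring cuts that keep the arene (C3–C3a or O1–C2) create or invert a stereocentre while the heterocycle closes. This cut leaves C2 and C3 as spectators and draws ring A from a cheap pyrone with built-in regiochemistry. The forward reaction has three demands: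

- cycloaddition at a temperature that **7** survives;
- aromatisation by loss of silanol, not by opening of the O1–C7a bond;
- no ionisation of the C3–O bond.

For these reasons C3 carries a tert-butyldimethylsilyl ether and only the enol oxygen carries trimethylsilyl. The sequence runs through cycloadduct **9** and cyclohexadiene **10**.

**7 ⇒ 6 ⇒ 3 + 4.** The enol O–Si bond is cut to trans lactone **6**. The lactone C–O bond and the C2–isopropenyl bond are then cut, through hydroxy ester **5**, to aldehyde **3** and isopropenylmagnesium bromide **4**. The silyloxy stereocentre next to the aldehyde directs the addition in the Felkin–Anh sense to the anti alcohol, which lactonises to the trans lactone. Dihydroxylation of an E-β,γ-unsaturated ester would give the cis lactone instead. The addition must be non-chelated, so a bulky silyl ether is used.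

**3 ⇒ 2 ⇒ 1.** The aldehyde is traced to the α-silyloxy ester of **2**, and **2** to dimethyl (S)-malate **1**. Malate supplies C3 with the correct configuration and the four carbons that become C2, C3, C3a and C7a. The α-oxygen distinguishes its two esters, so the ester that becomes C2 can be half-reduced while the one that becomes C7a stays.

## Roads not taken

**Alternative 1:** The C3–C3a bond is cut. In the forward direction CrCl2 with catalytic NiCl2 turns aryl iodide aldehyde **A2** into an arylchromium species that adds to the tethered aldehyde. This closes the dihydrofuran and gives carbinol **A1**.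
- Merits: the arene arrives with its finished side chain, so the route is more convergent than the chosen one. Organochromium reagents tolerate both esters, and no thermally fragile dienophile is needed. In these respects this road is better.
- Weak points: C3 is created during ring closure, with only the adjacent C2 to direct it, so the trans outcome is not assured. The α-aryloxy aldehyde **A2** can epimerise at the future C2. After closure the tertiary silyl ether must be unmasked and dehydrated toward the terminal alkene, in the presence of an acid-labile benzylic ester, before the allylic oxidation.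
- Comparison: the chosen plan sets both ring stereocentres before the arene exists, where they are spectators, and carries the isopropenyl group intact from step 3.

**Alternative 2:** C3a–C7a, C4–C5 and C6–C7 are cut. Cp*RuCl(cod) would join diyne **A4**, a silyl ynol ether tethered to a terminal alkyne, with alkyne **A5** in a [2+2+2] cyclotrimerisation. This closes both rings and gives arylsilane **A3**.
- Merits: this is the most convergent of the four plans. Two rings form in one step, and the side-chain stereocentres are built on a small alkyne.
- Weak points: **A4** combines an ynol ether with a propargylic ester, both labile, and its anti-diol core poses the same stereochemical problem as lactone **6**. The isopropenyl alkene can enter the ruthenacycle. The regiochemistry rests on the steric effect of the silyl group. The C7–Si bond of **A3** must finally be cleaved with acid or fluoride, which threatens the benzylic esters.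
- Comparison: the chosen plan needs more linear steps, but its regiochemistry follows from polarity and it ends without a desilylation of the arene.

**Alternative 3:** The O1–C2 bond is cut as a ring contraction. Triflation of the C3 hydroxyl of trans chromanol **A7** would trigger a 1,2-shift of the ring oxygen onto that carbon with inversion. The former C2 of the chroman becomes the isopropenyl group, giving **A6**.
- Merits: 2,2-dimethylchromenes are easy to make, and a Jacobsen–Katsuki epoxidation would set both stereocentres by catalyst control. That is more dependable than the Felkin–Anh addition used here. The isopropenyl group arises directly and the end game is short.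
- Weak points: the key step is a cationic rearrangement run with a triflating agent on a molecule that already holds an ionisable para-alkoxybenzylic ester. It needs O1 antiperiplanar to the leaving group. It competes with elimination, with participation by the C4 oxygen, and with proton loss toward the enol ether, which would aromatise.
- Comparison: the chosen plan pays with a weaker stereocontrol element in step 3. In return its key step is neutral and pericyclic, and it makes only sp2 carbons.

Key step: step 5

Assumption: dimethyl (S)-malate **1** (the dimethyl ester of L-malic acid) and (R)-2-methylbutanoic acid **17** are bought in high enantiomeric purity; the acid is the less common antipode but a catalogue compound.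

## Route

Step 1
Reactants: 1 dimethyl (S)-malate
Product: 2 dimethyl (2S)-2-[(tert-butyldimethylsilyl)oxy]butanedioate
Conditions: TBSCl (1.2 equiv), imidazole (2.5 equiv), DMF, rt
Reagents that add atoms: tert-butyldimethylsilyl chloride, CC(C)(C)[Si](C)(C)Cl
Why: Standard silylation of a secondary α-hydroxy ester; the stereocentre is not touched. The bulky silyl ether later enforces non-chelated addition in step 3 and protects the C3 oxygen up to step 8.

Step 2
Reactants: 2 dimethyl (2S)-2-[(tert-butyldimethylsilyl)oxy]butanedioate
Product: 3 methyl (3S)-3-[(tert-butyldimethylsilyl)oxy]-4-oxobutanoate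
Conditions: iBu2AlH (1.05 equiv), CH2Cl2, −78 °C; MeOH, then aq. KNaC4H4O6; used crude
Reagents that add atoms: none
Why: Half-reduction of an ester with iBu2AlH at low temperature; the ester next to the silyloxy carbon is the more electrophilic one (inductive effect of the α-oxygen) and its aluminium hemiacetal is stable at −78 °C, so one equivalent should stop at the aldehyde and leave the distal ester. Regioselective half-reduction of O-protected malate diesters at the α-oxy ester is a known reaction type.

Step 3
Reactants: 3 methyl (3S)-3-[(tert-butyldimethylsilyl)oxy]-4-oxobutanoate; 4 isopropenylmagnesium bromide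
Product: 6 (4S,5R)-4-[(tert-butyldimethylsilyl)oxy]-5-(prop-1-en-2-yl)oxolan-2-one, via hydroxy ester 5 (not isolated)
Conditions: THF, −78 °C; aq. NH4Cl; then PPTS (cat.), CH2Cl2, rt
Reagents that add atoms: none
Why: Felkin–Anh addition of a Grignard reagent to an α-silyloxy aldehyde: the nucleophile attacks anti to the C–O bond, which should give the 3,4-anti alcohol 5 with the new centre (4R). Mild acid then closes the γ-hydroxy ester to the trans lactone (5-exo-trig lactonisation); the minor cis lactone should be removable by chromatography.

Step 4
Reactants: 6 (4S,5R)-4-[(tert-butyldimethylsilyl)oxy]-5-(prop-1-en-2-yl)oxolan-2-one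
Product: 7 (2R,3S)-3-[(tert-butyldimethylsilyl)oxy]-2-(prop-1-en-2-yl)-5-(trimethylsilyloxy)-2,3-dihydrofuran
Conditions: LiN(iPr)2 (1.1 equiv), Me3SiCl (1.3 equiv, present from the start), THF, −78 °C; pentane, filtration under argon; used crude
Reagents that add atoms: chlorotrimethylsilane, C[Si](C)(C)Cl
Why: Kinetic enolisation with internal silyl quench; the lactone enolate is trapped on oxygen as the silyl ketene acetal before the β-silyloxy group can be expelled. Neither stereocentre takes part.

Step 5
Reactants: 7 (2R,3S)-3-[(tert-butyldimethylsilyl)oxy]-2-(prop-1-en-2-yl)-5-(trimethylsilyloxy)-2,3-dihydrofuran; 8 methyl coumalate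
Product: 11 methyl (2R,3S)-3-[(tert-butyldimethylsilyl)oxy]-2-(prop-1-en-2-yl)-2,3-dihydro-1-benzofuran-5-carboxylate, via bridged lactone cycloadduct 9 (not isolated), via cyclohexadiene ketal 10 (not isolated)
Conditions: 8 (2 equiv), toluene, 100 °C, sealed tube
Reagents that add atoms: none
Why: Inverse-electron-demand Diels–Alder reaction: the electron-poor pyrone 8 is the diene through its C3=C4–C5=C6 unit and the electron-rich enol double bond of ketene acetal 7 is the dienophile. The nucleophilic β-carbon of 7 (future C3a) bonds to pyrone C6, the terminus conjugated with both carbonyl groups, and the acetal carbon (future C7a) bonds to pyrone C3, which gives bridged lactone 9 and places the ester para to O1. Retro-[4+2] loss of CO2 from 9 gives cyclohexadiene 10, and 1,2-elimination of Me3SiOH across C7a–C3a aromatises it to 11. The closest known reaction type is the cycloaddition of alkyl coumalates with ketene acetals, which ends in loss of CO2 and an alcohol and gives 4-alkoxybenzoates. Ring A is closed by an intermolecular [4+2] cycloaddition that forms C3a–C4 and C7a–C7, followed by cycloreversion and elimination; the dihydrofuran ring is already present in 7. No new stereocentre remains, since the sp3 centres made in 9 and 10 are erased on aromatisation, and C2 and C3 are spectators. Two selectivities are needed: the regiochemistry, secured by the matched polarisation of the partners, and the direction of aromatisation, where the silanolate is the better leaving group and the ring oxygen the better donor, so O1 should stay on C7a. The tert-butyldimethylsilyl ether on C3 and the neutral medium are meant to keep the allylic C3–O bond from ionising, and the excess of 8 keeps cycloaddition ahead of protodesilylation of 7 by the silanol set free.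

Step 6
Reactants: 11 methyl (2R,3S)-3-[(tert-butyldimethylsilyl)oxy]-2-(prop-1-en-2-yl)-2,3-dihydro-1-benzofuran-5-carboxylate
Product: 12 (2R,3S)-3-[(tert-butyldimethylsilyl)oxy]-N-methoxy-N-methyl-2-(prop-1-en-2-yl)-2,3-dihydro-1-benzofuran-5-carboxamide
Conditions: MeNH(OMe)·HCl (2 equiv), iPrMgCl (4 equiv), THF, −20 to 0 °C
Reagents that add atoms: N,O-dimethylhydroxylamine hydrochloride, CNOC.Cl
Why: Direct aminolysis of an ester by the chloromagnesium amide of N,O-dimethylhydroxylamine (Weinreb amide synthesis); the silyl ether and the alkene are inert.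

Step 7
Reactants: 12 (2R,3S)-3-[(tert-butyldimethylsilyl)oxy]-N-methoxy-N-methyl-2-(prop-1-en-2-yl)-2,3-dihydro-1-benzofuran-5-carboxamide
Product: 13 1-[(2R,3S)-3-[(tert-butyldimethylsilyl)oxy]-2-(prop-1-en-2-yl)-2,3-dihydro-1-benzofuran-5-yl]ethan-1-one
Conditions: MeMgBr (2 equiv), THF, 0 °C; aq. NH4Cl
Reagents that add atoms: methylmagnesium bromide, C[Mg]Br
Why: Weinreb ketone synthesis; the chelated tetrahedral intermediate survives until work-up, so addition stops at the methyl ketone.

Step 8
Reactants: 13 1-[(2R,3S)-3-[(tert-butyldimethylsilyl)oxy]-2-(prop-1-en-2-yl)-2,3-dihydro-1-benzofuran-5-yl]ethan-1-one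
Product: 14 1-[(2R,3S)-3-hydroxy-2-(prop-1-en-2-yl)-2,3-dihydro-1-benzofuran-5-yl]ethan-1-one
Conditions: Bu4NF (1.5 equiv), AcOH (1.5 equiv), THF, 0 °C to rt
Reagents that add atoms: none
Why: Fluoride cleavage of a silyl ether, buffered with acetic acid so that no free alkoxide meets the methyl ketone. The acetyl group para to O1 disfavours ionisation at C3, so dehydration to the benzofuran is not expected.

Step 9
Reactants: 14 1-[(2R,3S)-3-hydroxy-2-(prop-1-en-2-yl)-2,3-dihydro-1-benzofuran-5-yl]ethan-1-one
Product: 15 (2R,3S)-5-acetyl-2-(prop-1-en-2-yl)-2,3-dihydro-1-benzofuran-3-yl 3-methylbutanoate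
Conditions: 3-methylbutanoyl chloride (1.3 equiv), pyridine (3 equiv), DMAP (0.1 equiv), CH2Cl2, 0 °C
Reagents that add atoms: 3-methylbutanoyl chloride, CC(C)CC(=O)Cl
Why: DMAP-catalysed acylation of a secondary alcohol, done while the C3 hydroxyl is the only one in the molecule. The C3–O bond is not broken, so the configuration is retained.

Step 10
Reactants: 15 (2R,3S)-5-acetyl-2-(prop-1-en-2-yl)-2,3-dihydro-1-benzofuran-3-yl 3-methylbutanoate
Product: 16 (2R,3S)-5-[(1R)-1-hydroxyethyl]-2-(prop-1-en-2-yl)-2,3-dihydro-1-benzofuran-3-yl 3-methylbutanoate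
Conditions: (S)-Me-CBS oxazaborolidine [(3aS)-1-methyl-3,3-diphenyltetrahydro-1H,3H-pyrrolo[1,2-c][1,3,2]oxazaborole] (0.2 equiv), catecholborane (1.8 equiv), toluene, −78 to −40 °C
Reagents that add atoms: none
Why: Corey–Bakshi–Shibata reduction of an aryl methyl ketone; with the aryl group as the large substituent the (S)-catalyst should deliver hydride to the Si face and give the (R)-carbinol, as with acetophenone. Catecholborane is used as the hydride source so that the isopropenyl group is not hydroborated, and the remote ring stereocentres should not interfere.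

Step 11
Reactants: 16 (2R,3S)-5-[(1R)-1-hydroxyethyl]-2-(prop-1-en-2-yl)-2,3-dihydro-1-benzofuran-3-yl 3-methylbutanoate; 17 (R)-2-methylbutanoic acid
Product: 18 (1R)-1-[(2R,3S)-3-(3-methylbutanoyloxy)-2-(prop-1-en-2-yl)-2,3-dihydro-1-benzofuran-5-yl]ethyl (2R)-2-methylbutanoate
Conditions: DCC (1.3 equiv), DMAP (0.1 equiv), CH2Cl2, 0 °C to rt
Reagents that add atoms: none
Why: Steglich esterification under neutral conditions; the benzylic C–O bond of 16 is not broken, so C1′ keeps its configuration. Simple α-branched alkanoic acids are not expected to epimerise under carbodiimide activation.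

Step 12
Reactants: 18 (1R)-1-[(2R,3S)-3-(3-methylbutanoyloxy)-2-(prop-1-en-2-yl)-2,3-dihydro-1-benzofuran-5-yl]ethyl (2R)-2-methylbutanoate
Product: 20 (1R)-1-[(2R,3S)-3-(3-methylbutanoyloxy)-2-(3-oxoprop-1-en-2-yl)-2,3-dihydro-1-benzofuran-5-yl]ethyl (2R)-2-methylbutanoate (CNP0154159.1), via allylic alcohol 19 (not isolated)
Conditions: SeO2 (0.5 equiv), t-BuOOH (3 equiv), CH2Cl2, rt; aq. Na2S2O3 wash; then MnO2 (excess), CH2Cl2, rt
Reagents that add atoms: tert-butyl hydroperoxide, CC(C)(C)OO (source of the new oxygen atom, passed on through selenium dioxide, O=[Se]=O)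
Why: Selenium dioxide allylic oxidation (ene reaction, then [2,3]-sigmatropic shift) of a 1,1-disubstituted alkene should occur at the methyl group and not at the electron-poor, oxygen-bearing C2 methine, giving allylic alcohol 19 with some enal. MnO2, which oxidises only allylic and benzylic alcohols, then completes the conversion under neutral conditions; the catalytic room-temperature variant is chosen to spare the two benzylic esters.

## Compound list

1 | dimethyl (S)-malate | O[C@@H](CC(=O)OC)C(=O)OC | starting material
2 | dimethyl (2S)-2-[(tert-butyldimethylsilyl)oxy]butanedioate | CC(C)(C)[Si](C)(C)O[C@@H](CC(=O)OC)C(=O)OC | intermediate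
3 | methyl (3S)-3-[(tert-butyldimethylsilyl)oxy]-4-oxobutanoate | CC(C)(C)[Si](C)(C)O[C@@H](CC(=O)OC)C=O | intermediate
4 | isopropenylmagnesium bromide | C=C(C)[Mg]Br | starting material
5 | methyl (3S,4R)-3-[(tert-butyldimethylsilyl)oxy]-4-hydroxy-5-methylhex-5-enoate (hydroxy ester, not isolated) | COC(=O)C[C@H](O[Si](C)(C)C(C)(C)C)[C@H](O)C(C)=C | intermediate
6 | (4S,5R)-4-[(tert-butyldimethylsilyl)oxy]-5-(prop-1-en-2-yl)oxolan-2-one | C=C(C)[C@H]1OC(=O)C[C@@H]1O[Si](C)(C)C(C)(C)C | intermediate
7 | (2R,3S)-3-[(tert-butyldimethylsilyl)oxy]-2-(prop-1-en-2-yl)-5-(trimethylsilyloxy)-2,3-dihydrofuran | C=C(C)[C@H]1OC(O[Si](C)(C)C)=C[C@@H]1O[Si](C)(C)C(C)(C)C | intermediate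
8 | methyl coumalate (methyl 2-oxo-2H-pyran-5-carboxylate) | COC(=O)C1=COC(=O)C=C1 | starting material
9 | bridged lactone cycloadduct of 7 and 8 (not isolated): methyl 3-oxo-2-oxabicyclo[2.2.2]oct-5-ene-6-carboxylate fused at C7–C8 to the tetrahydrofuran ring, C8 being the ketal carbon with OSiMe3 and O1, C7 the future C3a; new sp3 centres undefined | C=C(C)[C@H]1OC2(O[Si](C)(C)C)C3C=C(C(=O)OC)C(OC3=O)C2[C@@H]1O[Si](C)(C)C(C)(C)C | intermediate
10 | methyl (2R,3S)-3-[(tert-butyldimethylsilyl)oxy]-2-(prop-1-en-2-yl)-7a-(trimethylsilyloxy)-2,3,3a,7a-tetrahydro-1-benzofuran-5-carboxylate (cyclohexadiene ketal, not isolated; C3a and C7a undefined) | C=C(C)[C@H]1OC2(O[Si](C)(C)C)C=CC(C(=O)OC)=CC2[C@@H]1O[Si](C)(C)C(C)(C)C | intermediate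
11 | methyl (2R,3S)-3-[(tert-butyldimethylsilyl)oxy]-2-(prop-1-en-2-yl)-2,3-dihydro-1-benzofuran-5-carboxylate | C=C(C)[C@H]1Oc2ccc(C(=O)OC)cc2[C@@H]1O[Si](C)(C)C(C)(C)C | intermediate
12 | (2R,3S)-3-[(tert-butyldimethylsilyl)oxy]-N-methoxy-N-methyl-2-(prop-1-en-2-yl)-2,3-dihydro-1-benzofuran-5-carboxamide | C=C(C)[C@H]1Oc2ccc(C(=O)N(C)OC)cc2[C@@H]1O[Si](C)(C)C(C)(C)C | intermediate
13 | 1-[(2R,3S)-3-[(tert-butyldimethylsilyl)oxy]-2-(prop-1-en-2-yl)-2,3-dihydro-1-benzofuran-5-yl]ethan-1-one | C=C(C)[C@H]1Oc2ccc(C(C)=O)cc2[C@@H]1O[Si](C)(C)C(C)(C)C | intermediate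
14 | 1-[(2R,3S)-3-hydroxy-2-(prop-1-en-2-yl)-2,3-dihydro-1-benzofuran-5-yl]ethan-1-one | C=C(C)[C@H]1Oc2ccc(C(C)=O)cc2[C@@H]1O | intermediate
15 | (2R,3S)-5-acetyl-2-(prop-1-en-2-yl)-2,3-dihydro-1-benzofuran-3-yl 3-methylbutanoate | C=C(C)[C@H]1Oc2ccc(C(C)=O)cc2[C@@H]1OC(=O)CC(C)C | intermediate
16 | (2R,3S)-5-[(1R)-1-hydroxyethyl]-2-(prop-1-en-2-yl)-2,3-dihydro-1-benzofuran-3-yl 3-methylbutanoate | C=C(C)[C@H]1Oc2ccc([C@@H](C)O)cc2[C@@H]1OC(=O)CC(C)C | intermediate
17 | (R)-2-methylbutanoic acid | CC[C@@H](C)C(=O)O | starting material
18 | (1R)-1-[(2R,3S)-3-(3-methylbutanoyloxy)-2-(prop-1-en-2-yl)-2,3-dihydro-1-benzofuran-5-yl]ethyl (2R)-2-methylbutanoate | C=C(C)[C@H]1Oc2ccc([C@@H](C)OC(=O)[C@H](C)CC)cc2[C@@H]1OC(=O)CC(C)C | intermediate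
19 | (1R)-1-[(2R,3S)-2-(3-hydroxyprop-1-en-2-yl)-3-(3-methylbutanoyloxy)-2,3-dihydro-1-benzofuran-5-yl]ethyl (2R)-2-methylbutanoate (allylic alcohol, not isolated) | C=C(CO)[C@H]1Oc2ccc([C@@H](C)OC(=O)[C@H](C)CC)cc2[C@@H]1OC(=O)CC(C)C | intermediate
20 | (1R)-1-[(2R,3S)-3-(3-methylbutanoyloxy)-2-(3-oxoprop-1-en-2-yl)-2,3-dihydro-1-benzofuran-5-yl]ethyl (2R)-2-methylbutanoate (CNP0154159.1) | C=C(C=O)[C@H]1Oc2ccc([C@@H](C)OC(=O)[C@H](C)CC)cc2[C@@H]1OC(=O)CC(C)C | target

## Step count and least certain steps

Total step count: 12. Longest linear sequence: 12 steps (1 to 20); compounds 4, 8 and 17 enter as purchased reagents.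

**Step 5 (key step).** Three processes can divert it. The first is ionisation of the allylic C3–O bond of the electron-rich ketene acetal at 100 °C, which leads to an aromatic silyloxyfuran and destroys both stereocentres. The second is protodesilylation of unreacted ketene acetal by the silanol that the aromatisation releases. The third is aromatisation of the cyclohexadiene by opening of the O1–C7a bond instead of loss of silanol, which would give a ring-opened aryl silyl ether. All three stem from the lability of the silyl ketene acetal.

The fallback replaces it by the O-methyl ketene acetal, the dienophile class for which the coumalate reaction is documented. It sets out from lactone 6. O-Methylation with Me3O·BF4 in CH2Cl2 gives the oxolanium tetrafluoroborate F1. Deprotonation with iPr2NEt gives (2R,3S)-3-[(tert-butyldimethylsilyl)oxy]-5-methoxy-2-(prop-1-en-2-yl)-2,3-dihydrofuran F2, which cannot be desilylated. F2 is heated with 8 in toluene over 4 Å molecular sieves; bridged adduct F3 loses CO2 to cyclohexadiene ketal F4, and loss of methanol returns the route to 11. The price is that the aromatisation then has to choose between two alkoxy groups.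

**Step 4.** The lactone enolate carries a β-silyloxy leaving group. E1cB elimination to the butenolide can compete with silylation, and partial C-silylation or hydrolysis during the non-aqueous work-up would lower the purity of 7.

The fallback removes the leaving group ability by going through the alkoxide–enolate dianion. It sets out from 6. HF·pyridine gives (4S,5R)-4-hydroxy-5-(prop-1-en-2-yl)oxolan-2-one F5. Two equivalents of LiN(iPr)2 followed by Me3SiCl give the bis(trimethylsilyl) ketene acetal F6. Heating with 8 gives, through bridged adduct F7 and cyclohexadiene ketal F8, the trimethylsilyl ether F9. K2CO3 in methanol releases hydroxy ester F10, and TBSCl with imidazole returns the route to 11.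

**Step 3.** Facial selectivity may be only moderate, because a magnesium reagent in THF can partly override the Felkin–Anh preference. Migration of the silyl group in the magnesium alkoxide on warming would blur the outcome further.

The fallback changes the organometallic partner from a basic Grignard reagent to a non-basic organochromium species. Aldehyde 3 is coupled with 2-bromopropene under Nozaki–Hiyama–Kishi conditions (CrCl2, catalytic NiCl2, DMSO). Such couplings with α-oxygenated aldehydes follow the same anti sense without chelation or silyl migration. The product is the chromium alkoxide of 5, and acid work-up brings the route back to 6.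

**Step 2.** The hydride may attack the distal ester, or over-reduction to the diol may occur. The α-silyloxy aldehyde can also epimerise or lose the silyloxy group by β-elimination if it is stored.

The fallback differentiates the two esters by hydroxyl-directed reduction before silylation. It sets out from 1. BH3·SMe2 with catalytic NaBH4 reduces only the ester next to the free hydroxyl and gives methyl (3S)-3,4-dihydroxybutanoate F11. TBSCl with imidazole gives the bis-silyl ether F12. HF·pyridine in pyridine–THF frees the primary alcohol F13, and Dess–Martin oxidation returns the route to 3.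

**Step 12.** The 1,1-disubstituted alkene reacts slowly, and the selenous acid formed can promote ionisation of the para-alkoxybenzylic C1′ ester or loss of isovaleric acid from C3 toward the benzofuran. The enal can also be over-oxidised.

The fallback avoids selenium and acid by an allylic halogenation followed by N-oxide oxidation. It sets out from 18. Selenium-catalysed ene-type chlorination (N-chlorosuccinimide, catalytic PhSeCl, CH2Cl2, rt) gives the allylic chloride F14, whose constitution is unambiguous because the allylic shift of an isopropenyl group regenerates the same skeleton. N-Methylmorpholine N-oxide with catalytic NaI in acetonitrile (Ganem-type oxidation) converts F14 into 20.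

## Further compounds

F1 | step 5 | (4S,5R)-4-[(tert-butyldimethylsilyl)oxy]-2-methoxy-5-(prop-1-en-2-yl)-4,5-dihydro-3H-furan-1-ium tetrafluoroborate | C=C(C)[C@H]1[O+]=C(OC)C[C@@H]1O[Si](C)(C)C(C)(C)C.F[B-](F)(F)F
F2 | step 5 | (2R,3S)-3-[(tert-butyldimethylsilyl)oxy]-5-methoxy-2-(prop-1-en-2-yl)-2,3-dihydrofuran | C=C(C)[C@H]1OC(OC)=C[C@@H]1O[Si](C)(C)C(C)(C)C
F3 | step 5 | bridged lactone cycloadduct of F2 and 8 (methoxy analogue of 9; new sp3 centres undefined) | C=C(C)[C@H]1OC2(OC)C3C=C(C(=O)OC)C(OC3=O)C2[C@@H]1O[Si](C)(C)C(C)(C)C
F4 | step 5 | methyl (2R,3S)-3-[(tert-butyldimethylsilyl)oxy]-7a-methoxy-2-(prop-1-en-2-yl)-2,3,3a,7a-tetrahydro-1-benzofuran-5-carboxylate | C=C(C)[C@H]1OC2(OC)C=CC(C(=O)OC)=CC2[C@@H]1O[Si](C)(C)C(C)(C)C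
F5 | step 4 | (4S,5R)-4-hydroxy-5-(prop-1-en-2-yl)oxolan-2-one | C=C(C)[C@H]1OC(=O)C[C@@H]1O
F6 | step 4 | (2R,3S)-2-(prop-1-en-2-yl)-3,5-bis(trimethylsilyloxy)-2,3-dihydrofuran | C=C(C)[C@H]1OC(O[Si](C)(C)C)=C[C@@H]1O[Si](C)(C)C
F7 | step 4 | bridged lactone cycloadduct of F6 and 8 (C3 trimethylsilyl analogue of 9; new sp3 centres undefined) | C=C(C)[C@H]1OC2(O[Si](C)(C)C)C3C=C(C(=O)OC)C(OC3=O)C2[C@@H]1O[Si](C)(C)C
F8 | step 4 | methyl (2R,3S)-2-(prop-1-en-2-yl)-3,7a-bis(trimethylsilyloxy)-2,3,3a,7a-tetrahydro-1-benzofuran-5-carboxylate | C=C(C)[C@H]1OC2(O[Si](C)(C)C)C=CC(C(=O)OC)=CC2[C@@H]1O[Si](C)(C)C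
F9 | step 4 | methyl (2R,3S)-2-(prop-1-en-2-yl)-3-(trimethylsilyloxy)-2,3-dihydro-1-benzofuran-5-carboxylate | C=C(C)[C@H]1Oc2ccc(C(=O)OC)cc2[C@@H]1O[Si](C)(C)C
F10 | step 4 | methyl (2R,3S)-3-hydroxy-2-(prop-1-en-2-yl)-2,3-dihydro-1-benzofuran-5-carboxylate | C=C(C)[C@H]1Oc2ccc(C(=O)OC)cc2[C@@H]1O
F0 | step 3 | none | none
F11 | step 2 | methyl (3S)-3,4-dihydroxybutanoate | O[C@@H](CC(=O)OC)CO
F12 | step 2 | methyl (3S)-3,4-bis[(tert-butyldimethylsilyl)oxy]butanoate | CC(C)(C)[Si](C)(C)O[C@@H](CC(=O)OC)CO[Si](C)(C)C(C)(C)C
F13 | step 2 | methyl (3S)-3-[(tert-butyldimethylsilyl)oxy]-4-hydroxybutanoate | CC(C)(C)[Si](C)(C)O[C@@H](CC(=O)OC)CO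
F14 | step 12 | (1R)-1-[(2R,3S)-2-(3-chloroprop-1-en-2-yl)-3-(3-methylbutanoyloxy)-2,3-dihydro-1-benzofuran-5-yl]ethyl (2R)-2-methylbutanoate | C=C(CCl)[C@H]1Oc2ccc([C@@H](C)OC(=O)[C@H](C)CC)cc2[C@@H]1OC(=O)CC(C)C
A1 | alternative 1 | (1R)-1-{(2S,3S)-3-hydroxy-2-[2-(triethylsilyloxy)propan-2-yl]-2,3-dihydro-1-benzofuran-5-yl}ethyl (2R)-2-methylbutanoate (trans) | CC[Si](CC)(CC)OC(C)(C)[C@H]1Oc2ccc([C@@H](C)OC(=O)[C@H](C)CC)cc2[C@@H]1O
A2 | alternative 1 | (1R)-1-(3-iodo-4-{[(2R)-3-methyl-1-oxo-3-(triethylsilyloxy)butan-2-yl]oxy}phenyl)ethyl (2R)-2-methylbutanoate | CC[Si](CC)(CC)OC(C)(C)[C@H](C=O)Oc1ccc([C@@H](C)OC(=O)[C@H](C)CC)cc1I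
A3 | alternative 2 | (1R)-1-[(2R,3S)-3-(3-methylbutanoyloxy)-2-(prop-1-en-2-yl)-7-(trimethylsilyl)-2,3-dihydro-1-benzofuran-5-yl]ethyl (2R)-2-methylbutanoate | C=C(C)[C@H]1Oc2c([Si](C)(C)C)cc([C@@H](C)OC(=O)[C@H](C)CC)cc2[C@@H]1OC(=O)CC(C)C
A4 | alternative 2 | (3S,4R)-5-methyl-4-{[2-(trimethylsilyl)ethynyl]oxy}hex-5-en-1-yn-3-yl 3-methylbutanoate | C=C(C)[C@@H](OC#C[Si](C)(C)C)[C@H](C#C)OC(=O)CC(C)C
A5 | alternative 2 | (2R)-but-3-yn-2-yl (2R)-2-methylbutanoate | C#C[C@@H](C)OC(=O)[C@H](C)CC
A6 | alternative 3 | (1R)-1-[(2R,3S)-3-[(tert-butyldimethylsilyl)oxy]-2-(prop-1-en-2-yl)-2,3-dihydro-1-benzofuran-5-yl]ethyl (2R)-2-methylbutanoate | C=C(C)[C@H]1Oc2ccc([C@@H](C)OC(=O)[C@H](C)CC)cc2[C@@H]1O[Si](C)(C)C(C)(C)C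
A7 | alternative 3 | (1R)-1-[(3R,4S)-4-[(tert-butyldimethylsilyl)oxy]-3-hydroxy-2,2-dimethyl-3,4-dihydro-2H-chromen-6-yl]ethyl (2R)-2-methylbutanoate (trans) | CC1(C)Oc2ccc([C@@H](C)OC(=O)[C@H](C)CC)cc2[C@H](O[Si](C)(C)C(C)(C)C)[C@H]1O
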